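**Retrosynthetic overview**
- The target is (S,E)-Ar–CH=CH–CH(CH3)–Ar with two identical aryl groups (Ar = 7-methoxy-2,2-dimethyl-2H-chromen-6-yl), so one aryl bromide ArBr serves both halves.
- Key disconnection: the Ar–C1 bond and the C1=C2 alkene are made together by palladium coupling of ArBr with the N-tosylhydrazone of (S)-3-arylbutanal; the former aldehyde carbon enters as a nucleophilic diazo carbon.
- The C3 stereocentre is set one step earlier by rhodium/chiral-diene 1,4-addition of ArB(OH)2 to (E)-but-2-enal.
- ArB(OH)2 comes from ArBr by bromine–lithium exchange and borylation.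
- Ring order: the pyran ring is built first and only once (4-bromo-3-methoxyphenol + 3-methylbut-2-enal); no ring is formed later, and the second chromene arrives ready-made in the last step.

Assumption: the SMILES is read as the S-configured, E-alkene isomer (C28H32O4) with two identical 7-methoxy-2,2-dimethyl-2H-chromen-6-yl groups.

**Step 1**
Reactants: 1 4-bromo-3-methoxyphenol; 2 3-methylbut-2-enal
Product: 5 6-bromo-7-methoxy-2,2-dimethyl-2H-chromene, via benzodioxaborinine 3 (not isolated), via ortho-quinone methide 4 (not isolated)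
Conditions: 2 (1.5 equiv), PhB(OH)2 (1.0 equiv, recovered), AcOH (0.3 equiv), toluene, reflux, Dean–Stark
Reagents that add atoms: none
Why: Phenylboronic-acid-templated ortho-condensation of a phenol with an enal, in which the boronate delivers the aldehyde to the free ortho carbon para to OMe to give 3, which fragments on heating to ortho-quinone methide 4 that closes by oxa-6π electrocyclisation to the 2H-chromene.

**Step 2**
Reactants: 5 6-bromo-7-methoxy-2,2-dimethyl-2H-chromene
Product: 8 (7-methoxy-2,2-dimethyl-2H-chromen-6-yl)boronic acid, via aryllithium 6 (not isolated), via lithium aryltriisopropoxyborate 7 (not isolated)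
Conditions: n-BuLi (1.05 equiv), THF, −78 °C; B(OiPr)3 (1.5 equiv), −78 °C to rt; 1 M HCl (aq), 0 °C, 10 min
Reagents that add atoms: triisopropyl borate CC(C)OB(OC(C)C)OC(C)C; water O
Why: Lithiation–borylation, in which bromine–lithium exchange at −78 °C (faster than any reaction at the chromene) gives aryllithium 6, the borate ester traps it as ate complex 7, and brief cold acidic hydrolysis releases the boronic acid.

**Step 3**
Reactants: 8 (7-methoxy-2,2-dimethyl-2H-chromen-6-yl)boronic acid; 9 (E)-but-2-enal
Product: 10 (3S)-3-(7-methoxy-2,2-dimethyl-2H-chromen-6-yl)butanal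
Conditions: 8 (1.5 equiv), 9 (1.0 equiv), [RhCl(C2H4)2]2 (2.5 mol%), (1R,4R)-2,5-diphenylbicyclo[2.2.2]octa-2,5-diene (5.5 mol%), KOH (0.2 equiv), 1,4-dioxane/H2O 10:1, 25 °C
Reagents that add atoms: none
Why: Hayashi–Miyaura rhodium-catalysed asymmetric 1,4-addition (transmetalation from boron to monovalent rhodium, enantioface-selective carborhodation of the enal, protonolysis of the oxa-π-allyl), in which the (R,R)-diene that delivers aryl groups to the α-re face of enones places the aryl on the si face of C3 of (E)-9 and so sets S at the new stereocentre, which is β to the carbonyl and cannot epimerise.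

**Step 4 (key step)**
Reactants: 10 (3S)-3-(7-methoxy-2,2-dimethyl-2H-chromen-6-yl)butanal; 11 4-methylbenzenesulfonohydrazide; 5 6-bromo-7-methoxy-2,2-dimethyl-2H-chromene
Product: 14 6,6'-[(1E,3S)-but-1-ene-1,3-diyl]bis(7-methoxy-2,2-dimethyl-2H-chromene), via N-tosylhydrazone 12 (not isolated), via diazoalkane 13 (not isolated)
Conditions: 11 (1.05 equiv), 1,4-dioxane, 60 °C, 1 h; then 5 (1.1 equiv), Pd2(dba)3 (2 mol%), 2-dicyclohexylphosphino-2',4',6'-triisopropylbiphenyl (8 mol%), LiOtBu (2.4 equiv), 90 °C
Reagents that add atoms: none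
Why: Barluenga cross-coupling of a sulfonylhydrazone with an aryl halide, in which LiOtBu turns 12 into diazoalkane 13 (Bamford–Stevens) whose former aldehyde carbon is now nucleophilic and attacks the arylpalladium bromide formed from 5 and zerovalent palladium, so that two carbons that are both electrophilic in their parent functions (C=O and C–Br) are joined through a palladium carbene, migratory aryl insertion and syn β-hydride elimination from C2, which gives the conjugated E-alkene and leaves the S stereocentre at C3 untouched.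

**Compound list**
1 | 4-bromo-3-methoxyphenol | COc1cc(O)ccc1Br | starting material
2 | 3-methylbut-2-enal | CC(C)=CC=O | starting material
3 | 6-bromo-7-methoxy-4-(2-methylprop-1-en-1-yl)-2-phenyl-4H-1,3,2-benzodioxaborinine (racemic) | COc1cc2OB(c3ccccc3)OC(C=C(C)C)c2cc1Br | intermediate
4 | 4-bromo-3-methoxy-6-(3-methylbut-2-en-1-ylidene)cyclohexa-2,4-dien-1-one | O=C1C=C(OC)C(Br)=CC1=CC=C(C)C | intermediate
5 | 6-bromo-7-methoxy-2,2-dimethyl-2H-chromene | COc1cc2OC(C)(C)C=Cc2cc1Br | intermediate
6 | (7-methoxy-2,2-dimethyl-2H-chromen-6-yl)lithium | [Li]c1cc2C=CC(C)(C)Oc2cc1OC | intermediate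
7 | lithium (7-methoxy-2,2-dimethyl-2H-chromen-6-yl)tri(propan-2-yloxy)borate | [Li+].COc1cc2OC(C)(C)C=Cc2cc1[B-](OC(C)C)(OC(C)C)OC(C)C | intermediate
8 | (7-methoxy-2,2-dimethyl-2H-chromen-6-yl)boronic acid | COc1cc2OC(C)(C)C=Cc2cc1B(O)O | intermediate
9 | (E)-but-2-enal | C/C=C/C=O | starting material
10 | (3S)-3-(7-methoxy-2,2-dimethyl-2H-chromen-6-yl)butanal | O=CC[C@H](C)c1cc2C=CC(C)(C)Oc2cc1OC | intermediate
11 | 4-methylbenzenesulfonohydrazide | Cc1ccc(cc1)S(=O)(=O)NN | starting material
12 | N'-[(1E,3S)-3-(7-methoxy-2,2-dimethyl-2H-chromen-6-yl)butylidene]-4-methylbenzenesulfonohydrazide | Cc1ccc(cc1)S(=O)(=O)N/N=C/C[C@H](C)c1cc2C=CC(C)(C)Oc2cc1OC | intermediate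
13 | 6-[(2S)-4-diazobutan-2-yl]-7-methoxy-2,2-dimethyl-2H-chromene | [N-]=[N+]=CC[C@H](C)c1cc2C=CC(C)(C)Oc2cc1OC | intermediate
14 | 6,6'-[(1E,3S)-but-1-ene-1,3-diyl]bis(7-methoxy-2,2-dimethyl-2H-chromene) (CNP0212142.1) | COc1cc2c(cc1/C=C/[C@H](C)c1cc3c(cc1OC)OC(C)(C)C=C3)C=CC(C)(C)O2 | target

**Totals**
Total step count: 4. Longest linear sequence: 4 (1 → 5 → 8 → 10 → 14); bromide 5 is used a second time in the last step.

**Three steps most likely to fail**

Step 4. The electron-rich, ortho-substituted bromide 5 adds slowly to zerovalent palladium, so the unstabilised diazoalkane 13 may decay first (Bamford–Stevens alkene, azine). A palladium hydride or hot LiOtBu could also move the alkene into conjugation with the other ring, which would erase C3. The fallback sets out from 10 and 5 and comes back at 14. Bromide 5 is lithiated (n-BuLi, THF, −78 °C) to 6, which adds to aldehyde 10 to give (3S)-1,3-bis(7-methoxy-2,2-dimethyl-2H-chromen-6-yl)butan-1-ol F1 as both C1 epimers. MsCl and Et3N in CH2Cl2 (0 °C to rt) then convert it to 14: the doubly alkoxy-activated benzylic mesylate ionises and loses a C2 proton (E1), which can only give the conjugated E-alkene. Base is present throughout, so the acid-labile styrene and chromenes are protected, and C3 is not involved.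

Step 3. But-2-enal is prone to 1,2-addition and aldol reactions, boronic acid 8 can protodeboronate, and the small methyl group may limit the selectivity. The S sense is a model-based prediction that has to be checked by chiral HPLC on the first run; if it is reversed, the (1S,4S)-diene is used. The fallback sets out from 5 and comes back at 10. Mg in THF converts 5 into (7-methoxy-2,2-dimethyl-2H-chromen-6-yl)magnesium bromide F2. With CuI (10 mol%) in THF/Me2S at −30 °C this opens commercial (R)-4-methyloxetan-2-one at C4 by SN2 attack with inversion, giving (3S)-3-(7-methoxy-2,2-dimethyl-2H-chromen-6-yl)butanoic acid F3. LiAlH4 (THF, 0 °C) reduces it to (3S)-3-(7-methoxy-2,2-dimethyl-2H-chromen-6-yl)butan-1-ol F4, and Dess–Martin periodinane (NaHCO3, CH2Cl2, rt) returns 10.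

Step 1. Conversion of the moderately activated bromophenol may be modest, and some 5-methoxy regioisomer from closure at the crowded ortho carbon has to be separated. The fallback sets out from 1 and comes back at 5. O-Alkylation of 1 with 3-chloro-3-methylbut-1-yne (K2CO3, KI, CuI 5 mol%, acetone, 56 °C) gives 1-bromo-2-methoxy-4-[(2-methylbut-3-yn-2-yl)oxy]benzene F5. Heating this in N,N-diethylaniline at 190 °C causes an aromatic propargyl Claisen rearrangement, a 1,5-hydrogen shift to the same ortho-quinone methide 4, and electrocyclisation to 5.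

**Further compounds**
F1 | step 4 | (3S)-1,3-bis(7-methoxy-2,2-dimethyl-2H-chromen-6-yl)butan-1-ol (both C1 epimers) | OC(C[C@H](C)c1cc2C=CC(C)(C)Oc2cc1OC)c1cc2C=CC(C)(C)Oc2cc1OC
F2 | step 3 | (7-methoxy-2,2-dimethyl-2H-chromen-6-yl)magnesium bromide | Br[Mg]c1cc2C=CC(C)(C)Oc2cc1OC
F3 | step 3 | (3S)-3-(7-methoxy-2,2-dimethyl-2H-chromen-6-yl)butanoic acid | OC(=O)C[C@H](C)c1cc2C=CC(C)(C)Oc2cc1OC
F4 | step 3 | (3S)-3-(7-methoxy-2,2-dimethyl-2H-chromen-6-yl)butan-1-ol | OCC[C@H](C)c1cc2C=CC(C)(C)Oc2cc1OC
F5 | step 1 | 1-bromo-2-methoxy-4-[(2-methylbut-3-yn-2-yl)oxy]benzene | COc1cc(OC(C)(C)C#C)ccc1Br
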